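Assumption: the carbinol carbon of the target is (S) as drawn; TiCl2[TADDOLate] is made beforehand from commercial TADDOL [trans-2,2-dimethyl-α,α,α',α'-tetraphenyl-1,3-dioxolane-4,5-dimethanol] and TiCl2(OiPr)2 and counts as a reagent, not as a route step.

## Retrosynthetic overview

1. Key disconnection (last forward step): the Cα–OH bond of the ketol, made by enantioselective oxygen transfer to a chelated chiral titanium enolate of the complete, unprotected ketone; this C–O bond sets the only stereocentre.
2. That ketone is cut at the C5'–prenyl bond (Friedel–Crafts allylation) and then at the aryl–acyl bond (Friedel–Crafts acylation), which leads to resorcinol (1), 3-(4-methoxyphenyl)propanoic acid (2) and a C5 allylic alcohol.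
3. Forward: 1 + 2 → 3; 3 + 4 → 5; 5 → 8 through 6 and 7 (not isolated).
4. No ring is formed; ring A comes from 1 and ring B from 2.

## Route

Step 1
Reactants: 1 resorcinol; 2 3-(4-methoxyphenyl)propanoic acid
Product: 3 1-(2,4-dihydroxyphenyl)-3-(4-methoxyphenyl)propan-1-one
Conditions: BF3·OEt2 (neat, solvent and promoter), 85 °C, 2 h; aq. NaOAc work-up
Reagents that add atoms: none
Why: Nencki-type Friedel–Crafts acylation, in which the activated acid attacks resorcinol at C4 (para to one OH, ortho to the other), the 2-hydroxy ketone formed is protected from a second acylation by boron chelation, and cyclisation of 2 onto its own ring is disfavoured because that position is meta to the methoxy group.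

Step 2
Reactants: 3 1-(2,4-dihydroxyphenyl)-3-(4-methoxyphenyl)propan-1-one; 4 2-methylbut-3-en-2-ol
Product: 5 1-[2,4-dihydroxy-5-(3-methylbut-2-en-1-yl)phenyl]-3-(4-methoxyphenyl)propan-1-one
Conditions: BF3·OEt2 (0.5 equiv), 4 (1.2 equiv, slow addition), 1,4-dioxane, rt, 16 h; chromatography (3'-prenyl isomer removed, unreacted 3 recycled)
Reagents that add atoms: none
Why: Friedel–Crafts allylation, in which BF3 ionises the tertiary allylic alcohol to the 1,1-dimethylallyl cation, which is captured at its unhindered primary terminus by the most accessible activated position of ring A, C5' (ortho to the free 4'-OH, para to the chelated 2'-OH), in preference to the flanked C3' and to the less electron-rich ring B, while dioxane tempers the acid so that the ortho-prenyl phenol does not close to a chroman (expected 25–35 % of 5).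

Step 3
Reactants: 5 1-[2,4-dihydroxy-5-(3-methylbut-2-en-1-yl)phenyl]-3-(4-methoxyphenyl)propan-1-one
Product: 8 lespeflorin C2 as the (2S)-ketol, via trilithium trianion 6 (not isolated), via titanium enolate chelate 7 (not isolated)
Conditions: LiN(SiMe3)2 (3.3 equiv), THF, −78 → −20 °C; enantiopure TiCl2[TADDOLate] (1.15 equiv) of the sense that gives the (S)-ketol, −78 → −40 °C; (±)-trans-3-phenyl-2-(phenylsulfonyl)oxaziridine (1.5 equiv), −78 °C, 1 h; aq. NH4Cl / 1 M HCl, 0 °C
Reagents that add atoms: LiN(SiMe3)2, [Li+].C[Si](C)(C)[N-][Si](C)(C)C (Li in 6 and 7); TiCl2[TADDOLate], Cl[Ti]1(Cl)OC(c2ccccc2)(c2ccccc2)C2OC(C)(C)OC2C(c2ccccc2)(c2ccccc2)O1 (Ti and diolate in 7); (±)-trans-3-phenyl-2-(phenylsulfonyl)oxaziridine, O=S(=O)(N1OC1c1ccccc1)c1ccccc1 (the new O of 8)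
Why: Proposed new method: the trianion 6 (made as for the acylation of unprotected polyhydroxyacetophenones) transmetalates to tetravalent titanium so that the 2'-phenoxide and the enolate oxygen of one molecule replace both chlorides of TiCl2[TADDOLate], giving the neutral pseudo-tetrahedral spiro chelate 7 in which the enolate is locked Z and coplanar with ring A and one π-face of Cα is blocked by the aryl groups of the C2-symmetric diolate, after which Cα attacks the oxaziridine oxygen (N–O cleavage, loss of the sulfonimine) on its open Si face to give the (S)-alkoxide, which stays metal-bound and so cannot re-enolise before the acidic quench, while the prenyl alkene is inert to this oxidant at −78 °C; the closest known reaction types are the oxaziridine hydroxylation of alkali-metal and titanium enolates, the modest-ee oxidation of monodentate chiral diolate–titanium ketone enolates, and the two-point binding of 2'-hydroxyaryl ketones to chiral diol–boron Lewis acids, but a phenoxide-anchored chiral titanium enolate of an unprotected 2'-hydroxyaryl ketone has not been hydroxylated before, and the facial sense of the ligand is not assigned in advance and is to be established by chiral HPLC and CD, both its enantiomers being equally available.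

## Compound list

1 | resorcinol | Oc1cccc(O)c1 | starting material
2 | 3-(4-methoxyphenyl)propanoic acid | COc1ccc(CCC(=O)O)cc1 | starting material
3 | 1-(2,4-dihydroxyphenyl)-3-(4-methoxyphenyl)propan-1-one | COc1ccc(CCC(=O)c2ccc(O)cc2O)cc1 | intermediate
4 | 2-methylbut-3-en-2-ol | CC(C)(O)C=C | starting material
5 | 1-[2,4-dihydroxy-5-(3-methylbut-2-en-1-yl)phenyl]-3-(4-methoxyphenyl)propan-1-one | COc1ccc(CCC(=O)c2cc(CC=C(C)C)c(O)cc2O)cc1 | intermediate
6 | trilithium salt of 5: (Z)-enolate, 2'-phenoxide and 4'-phenoxide | [Li+].[Li+].[Li+].COc1ccc(C/C=C(\[O-])c2cc(CC=C(C)C)c([O-])cc2[O-])cc1 | intermediate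
7 | spiro titanium chelate of the (Z)-enolate oxygen and 2'-phenoxide of 5 carrying TADDOLate (ligand stereocentres left unspecified in the SMILES here and in step 3), lithium 4'-phenoxide | COc1ccc(C/C=C2\O[Ti]3(Oc4cc([O-])c(CC=C(C)C)cc42)OC(c2ccccc2)(c2ccccc2)C2OC(C)(C)OC2C(c2ccccc2)(c2ccccc2)O3)cc1.[Li+] | intermediate
8 | lespeflorin C2, (2S)-1-[2,4-dihydroxy-5-(3-methylbut-2-en-1-yl)phenyl]-2-hydroxy-3-(4-methoxyphenyl)propan-1-one | COc1ccc(C[C@H](O)C(=O)c2cc(CC=C(C)C)c(O)cc2O)cc1 | target

## Step count and risks

Total step count: 3. Longest linear sequence: 3.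

Steps most likely to fail, most risky first:

Step 3 (proposed new method). The risks are incomplete formation of the trianion, aggregation through the lithium 4'-phenoxide or ligand redistribution at titanium that erodes the ee, and addition of the enolate to the sulfonimine by-product. The fallback uses known, reagent-controlled chemistry and sets out from 5. Silylation of both phenols (TBSCl, imidazole, DMF, 40 °C) gives 1-[2,4-bis(tert-butyldimethylsilyloxy)-5-(3-methylbut-2-en-1-yl)phenyl]-3-(4-methoxyphenyl)propan-1-one F4. Its sodium (Z)-enolate (NaN(SiMe3)2, THF, −78 °C) is oxidised with enantiopure [(8,8-dichlorocamphoryl)sulfonyl]oxaziridine, using the (+)-reagent, which by analogy with propiophenone-type enolates should give the (S)-ketol. This gives (2S)-1-[2,4-bis(tert-butyldimethylsilyloxy)-5-(3-methylbut-2-en-1-yl)phenyl]-2-hydroxy-3-(4-methoxyphenyl)propan-1-one F5. Buffered desilylation (Bu4NF/AcOH 1:1, THF, 0 °C) returns to the route at 8.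

Step 2. The risks are a modest yield, co-formation of the 3'-prenyl isomer, and chroman formation. The fallback fixes the regiochemistry with a halogen and sets out from 2. Acylation of commercial 4-bromoresorcinol (Oc1ccc(Br)c(O)c1) with 2 under the step 1 conditions (BF3·OEt2, 85 °C) gives 1-(5-bromo-2,4-dihydroxyphenyl)-3-(4-methoxyphenyl)propan-1-one F3. Stille coupling with tributyl(3-methylbut-2-en-1-yl)stannane (Pd(PPh3)4, DMF, 90 °C), which tolerates the free phenols and transfers the linear prenyl group, returns to the route at 5.

Step 1. The risks are O-acylation or diacylation and partial loss of the methyl ether in hot BF3·OEt2. The fallback builds the C3 chain by aldol chemistry and sets out from 1. Nencki acetylation (AcOH, ZnCl2, 140 °C) gives 1-(2,4-dihydroxyphenyl)ethan-1-one F1, which is also a cheap catalogue compound. Claisen–Schmidt condensation with 4-methoxybenzaldehyde (KOH, aq. EtOH, rt) gives (E)-1-(2,4-dihydroxyphenyl)-3-(4-methoxyphenyl)prop-2-en-1-one F2. Hydrogenation of the enone C=C (H2, 1 atm, Pd/C, EtOAc, stopped at one equivalent) returns to the route at 3.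

Further compounds
F1 | step 1 | 1-(2,4-dihydroxyphenyl)ethan-1-one | CC(=O)c1ccc(O)cc1O
F2 | step 1 | (E)-1-(2,4-dihydroxyphenyl)-3-(4-methoxyphenyl)prop-2-en-1-one | COc1ccc(/C=C/C(=O)c2ccc(O)cc2O)cc1
F3 | step 2 | 1-(5-bromo-2,4-dihydroxyphenyl)-3-(4-methoxyphenyl)propan-1-one | COc1ccc(CCC(=O)c2cc(Br)c(O)cc2O)cc1
F4 | step 3 | 1-[2,4-bis(tert-butyldimethylsilyloxy)-5-(3-methylbut-2-en-1-yl)phenyl]-3-(4-methoxyphenyl)propan-1-one | COc1ccc(CCC(=O)c2cc(CC=C(C)C)c(O[Si](C)(C)C(C)(C)C)cc2O[Si](C)(C)C(C)(C)C)cc1
F5 | step 3 | (2S)-1-[2,4-bis(tert-butyldimethylsilyloxy)-5-(3-methylbut-2-en-1-yl)phenyl]-2-hydroxy-3-(4-methoxyphenyl)propan-1-one | COc1ccc(C[C@H](O)C(=O)c2cc(CC=C(C)C)c(O[Si](C)(C)C(C)(C)C)cc2O[Si](C)(C)C(C)(C)C)cc1
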